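**Plan**

1. Azulene numbering of the target: C3 = C(OH)iPr, C3a = ring-fusion CH, C4 = CH–O, C6 = C–Me, C8 = C=O, C8a = C–Me. The retrosynthesis cuts, in order: the ester C–O; the C6=C7 unsaturation (back to the saturated ketone); C4–H (back to a 4,8-dione); C4 and C8 are then rejoined to a cyclobutane-1,2-diol, which is cut at C8–C8a and C4–C3a; last, C3–OH and C3–iPr go back to a ring ketone.
2. Enabling feature: the C8 ketone carbon and the C4 carbinol carbon are 1,4-related across the ring-fusion bond C3a–C8a, and the arc C4–C5–C6(Me)–C7–C8 of the seven-membered ring is symmetric about C6. The seven-membered ring is therefore a masked, C_s-symmetric cyclopentene-1,2-diol joined to the five-membered ring through a cyclobutane, and one enone–alkene [2+2] photocycloaddition makes both bonds with no regiochemical question.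
3. Forward: the five-membered ring comes from a silyloxycyclopentenone; the photocycloaddition with a 4-methylcyclopentene-1,2-diol bis(silyl ether) (from 3-methylglutarate) gives a 5-4-5 tricycle; the isopropyl carbinol is built on the rigid tricycle; glycol cleavage then opens the cyclobutane and the seven-membered ring appears; ring-fusion epimerisation, directed reduction, esterification and dehydrogenation finish.
4. Stereochemistry: absolute configuration comes from (R)-4-silyloxycyclopentenone, whose silyloxy group steers the photocycloaddition (quaternary C8a) and is then eliminated; C3 from exo-face hydration of the tricycle; C3a from thermodynamic epimerisation to the trans-fused bicycle; C4 from hydride delivery by the C3 hydroxyl.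

Key step: step 3

Remark: the CHMe carbon that becomes C6 is stereogenic from step 3 to step 11 and is expected to form as a mixture of epimers; it becomes sp2 in step 12, so its descriptor is left open in names and SMILES.

**Route**

Step 1
Reactants: 1 (R)-4-(tert-butyldimethylsilyloxy)cyclopent-2-en-1-one
Product: 3 (R)-4-(tert-butyldimethylsilyloxy)-3-methylcyclopent-2-en-1-one, via trimethylsilyl enol ether 2 (not isolated)
Conditions: MeMgBr, CuBr·SMe2 (5 mol %), TMSCl, THF, −78 °C, Et3N quench; crude 2: Pd(OAc)2 (10 mol %), O2 (1 atm), DMSO, rt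
Reagents that add atoms: methylmagnesium bromide (C[Mg]Br); chlorotrimethylsilane (C[Si](C)(C)Cl)
Why: Copper-catalysed conjugate addition of the methyl Grignard reagent anti to the silyloxy group with in situ O-silylation gives the regiodefined enol ether 2, whose trimethylsilyl group is lost again in the catalytic aerobic Saegusa–Ito oxidation (palladium enolate, syn β-hydride elimination of the C3–H) that restores the enone with the methyl group in place while the C4 stereocentre is untouched.

Step 2
Reactants: 4 dimethyl 3-methylpentanedioate (dimethyl 3-methylglutarate)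
Product: 5 4-methyl-1,2-bis(trimethylsilyloxy)cyclopent-1-ene
Conditions: Na, TMSCl, toluene, reflux
Reagents that add atoms: chlorotrimethylsilane (C[Si](C)(C)Cl)
Why: Rühlmann acyloin condensation, in which sodium reduces both esters, the ketyl radicals couple and chlorotrimethylsilane traps the enediolate, so that the symmetric five-carbon arc of the future seven-membered ring is closed into a cyclopentene bis(silyl enol ether).

Step 3
Reactants: 3 (R)-4-(tert-butyldimethylsilyloxy)-3-methylcyclopent-2-en-1-one; 5 4-methyl-1,2-bis(trimethylsilyloxy)cyclopent-1-ene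
Product: 6 cis-anti-cis 10-(tert-butyldimethylsilyloxy)-1,4-dimethyl-2,6-bis(trimethylsilyloxy)tricyclo[5.3.0.0^2,6]decan-8-one (cyclobutane anti to the silyloxy group at C10; H-7 cis to the 1-methyl group)
Conditions: hν (Pyrex filter, λ > 300 nm), 5 (4 equiv), hexane, −20 °C
Reagents that add atoms: none
Why: Excitation of the enone (n→π*), intersystem crossing and attack of the triplet on the electron-rich tetrasubstituted alkene of 5 give a triplet 1,4-biradical that closes after spin inversion, so that C1–C2 and C6–C7 of the tricycle (C8a–C8 and C4–C3a of the target) form in one photochemical operation. The closest known reaction type is the de Mayo-type [2+2] photocycloaddition of cyclopentenones with 1,2-bis(trimethylsilyloxy)cycloalkenes, used with later glycol cleavage as a two-carbon ring expansion to hydroazulenes. The only ring closed is the cyclobutane, by radical–radical recombination of the 1,4-biradical and not by a polar exo or endo closure; the seven-membered ring is latent in it as the C2–C6 bond that step 8 cleaves. The quaternary C1 is set by approach of 5 anti to the neighbouring silyloxy group, C7–H is forced cis to the 1-methyl group by the strain of the bicyclo[3.2.0] unit (corrected in step 9), the two silyloxy-bearing carbons are cis by ring constraint and are erased in step 8, and the CHMe carbon is not controlled and is erased in step 12. The step needs facial selectivity, secured by the C4 silyloxy group of 3, and cross-addition in preference to enone dimerisation, secured by light that only the enone absorbs and by an excess of 5; regioselectivity is not at issue because the two alkene carbons of 5 are equivalent by symmetry, and a cis-syn-cis adduct would converge with the cis-anti-cis one after step 8.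

Step 4
Reactants: 6 cis-anti-cis 10-(tert-butyldimethylsilyloxy)-1,4-dimethyl-2,6-bis(trimethylsilyloxy)tricyclo[5.3.0.0^2,6]decan-8-one
Product: 8 cis-anti-cis 1,4-dimethyl-2,6-bis(trimethylsilyloxy)tricyclo[5.3.0.0^2,6]decan-8-one, via tricyclic enone 7 (not isolated)
Conditions: DBU, CH2Cl2, 0 °C → rt; then H2 (1 atm), Pd/C, EtOAc, rt
Reagents that add atoms: none
Why: E1cB elimination of the β-silyloxy group through the enolate on the CH2 side removes the stereodirecting group (the silyl ethers on the cyclobutane offer no retro-aldol path), and catalytic hydrogenation of the resulting cyclopentenone C=C gives the saturated ketone without touching the quaternary stereocentre.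

Step 5
Reactants: 8 cis-anti-cis 1,4-dimethyl-2,6-bis(trimethylsilyloxy)tricyclo[5.3.0.0^2,6]decan-8-one
Product: 9 cis-anti-cis 1,4-dimethyl-2,6-bis(trimethylsilyloxy)tricyclo[5.3.0.0^2,6]dec-8-en-8-yl trifluoromethanesulfonate
Conditions: KN(SiMe3)2, THF, −78 °C; PhNTf2, −78 → 0 °C
Reagents that add atoms: N-phenylbis(trifluoromethanesulfonimide) (O=S(=O)(N(c1ccccc1)S(=O)(=O)C(F)(F)F)C(F)(F)F)
Why: Kinetic enolate formation with the bulky amide at the unhindered CH2 and not at the ring-fusion CH, followed by O-triflation of the potassium enolate, gives the less substituted enol triflate regioselectively.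

Step 6
Reactants: 9 cis-anti-cis 1,4-dimethyl-2,6-bis(trimethylsilyloxy)tricyclo[5.3.0.0^2,6]dec-8-en-8-yl trifluoromethanesulfonate
Product: 10 cis-anti-cis 1,4-dimethyl-8-(propan-2-yl)-2,6-bis(trimethylsilyloxy)tricyclo[5.3.0.0^2,6]dec-8-ene
Conditions: iPrMgCl, Fe(acac)3 (5 mol %), THF/NMP, −30 → 0 °C
Reagents that add atoms: isopropylmagnesium chloride (CC(C)[Mg]Cl)
Why: Iron-catalysed Kumada-type cross-coupling of an alkenyl triflate with an alkyl Grignard reagent is fast at low temperature, tolerates silyl ethers and accepts secondary alkyl groups, so the isopropyl group is attached at the sp2 carbon with no stereochemical issue.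

Step 7
Reactants: 10 cis-anti-cis 1,4-dimethyl-8-(propan-2-yl)-2,6-bis(trimethylsilyloxy)tricyclo[5.3.0.0^2,6]dec-8-ene
Product: 11 cis-anti-cis 1,4-dimethyl-8-(propan-2-yl)-2,6-bis(trimethylsilyloxy)tricyclo[5.3.0.0^2,6]decan-8-ol (8-OH exo, cis to the 1-methyl group and to H-7; isopropyl endo)
Conditions: Co(acac)2 (20 mol %), PhSiH3, O2 (1 atm), THF, rt
Reagents that add atoms: dioxygen (O=O)
Why: Mukaiyama hydration, in which hydrogen-atom transfer from a Co–H species to the CH end of the trisubstituted alkene gives the tertiary radical (Markovnikov), which should be trapped by O2 on the exo face of the bicyclo[3.2.0] unit, away from the cyclobutane and its endo silyloxy group, so that the hydroxyl ends cis to the angular methyl group.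

Step 8
Reactants: 11 cis-anti-cis 1,4-dimethyl-8-(propan-2-yl)-2,6-bis(trimethylsilyloxy)tricyclo[5.3.0.0^2,6]decan-8-ol
Product: 13 (3R,3aS,8aS)-3-hydroxy-6,8a-dimethyl-3-(propan-2-yl)perhydroazulene-4,8-dione (cis-fused), via tricyclic triol 12 (not isolated)
Conditions: PPTS (cat.), MeOH, 0 °C → rt; then NaIO4, H2O/THF, 0 °C → rt
Reagents that add atoms: none
Why: Mild acid methanolysis frees the two tertiary cyclobutanols while the molecule has no carbonyl group (no retro-aldol path), and periodate (Malaprade) cleavage of the cis-cyclobutane-1,2-diol opens the four-membered ring with relief of strain to the 1,4-diketone, which turns the former cyclopentene ring into the seven-membered ring and leaves the 1,3-related tertiary hydroxyl untouched.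

Step 9
Reactants: 13 (3R,3aS,8aS)-3-hydroxy-6,8a-dimethyl-3-(propan-2-yl)perhydroazulene-4,8-dione (cis-fused)
Product: 14 (3R,3aR,8aS)-3-hydroxy-6,8a-dimethyl-3-(propan-2-yl)perhydroazulene-4,8-dione (trans-fused)
Conditions: DBU (0.3 equiv), CH2Cl2, 0 °C → rt
Reagents that add atoms: none
Why: Base-mediated epimerisation through the C4 enolate should move the strained cis-fused isomer, in which the isopropyl group eclipses the C4 carbonyl carbon, to the trans-fused hydroazulenone, in which the C3 hydroxyl is cis to C4 and can hydrogen-bond to its carbonyl, while the quaternary C8a cannot epimerise.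

Step 10
Reactants: 14 (3R,3aR,8aS)-3-hydroxy-6,8a-dimethyl-3-(propan-2-yl)perhydroazulene-4,8-dione (trans-fused)
Product: 15 (3R,3aS,4S,8aS)-3,4-dihydroxy-6,8a-dimethyl-3-(propan-2-yl)perhydroazulen-8-one
Conditions: Me4NBH(OAc)3, MeCN/AcOH, −20 °C
Reagents that add atoms: none
Why: Evans–Saksena hydroxyl-directed reduction, in which the tertiary C3 hydroxyl exchanges onto boron and delivers hydride through a six-membered transition state to the β face of the C4 ketone (the α face is screened by the isopropyl group), should give the 4α alcohol, while the C8 ketone, remote from and trans to the hydroxyl, is not reduced by this weak hydride donor.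

Step 11
Reactants: 15 (3R,3aS,4S,8aS)-3,4-dihydroxy-6,8a-dimethyl-3-(propan-2-yl)perhydroazulen-8-one; 16 3,4,5-trimethoxybenzoyl chloride
Product: 17 (3R,3aS,4S,8aS)-3-hydroxy-6,8a-dimethyl-8-oxo-3-(propan-2-yl)perhydroazulen-4-yl 3,4,5-trimethoxybenzoate
Conditions: Et3N, DMAP (cat.), CH2Cl2, 0 °C → rt
Reagents that add atoms: none
Why: DMAP-catalysed acylation (nucleophilic catalysis) should take place only at the secondary equatorial C4 hydroxyl, because the tertiary C3 hydroxyl is too hindered to react with the acylpyridinium ion.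

Step 12
Reactants: 17 (3R,3aS,4S,8aS)-3-hydroxy-6,8a-dimethyl-8-oxo-3-(propan-2-yl)perhydroazulen-4-yl 3,4,5-trimethoxybenzoate
Product: 18 (3R,3aS,4S,8aS)-3-hydroxy-6,8a-dimethyl-8-oxo-3-(propan-2-yl)-1,2,3,3a,4,5,8,8a-octahydroazulen-4-yl 3,4,5-trimethoxybenzoate (target)
Conditions: IBX, DMSO, 65 °C
Reagents that add atoms: none
Why: IBX dehydrogenation of a ketone to its enone, in which the C8 ketone can enolise only towards C7 because C8a is quaternary, should give the conjugated C6=C7 double bond from either C6 epimer and leave the tertiary alcohol and the ester untouched.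

**Compound list**

1 | (R)-4-(tert-butyldimethylsilyloxy)cyclopent-2-en-1-one | O=C1C[C@@H](O[Si](C)(C)C(C)(C)C)C=C1 | starting material
2 | tert-butyldimethyl{[(1R,2R)-2-methyl-4-(trimethylsilyloxy)cyclopent-3-en-1-yl]oxy}silane (methyl trans to the silyloxy group) | C[Si](C)(C)OC1=C[C@@H](C)[C@H](O[Si](C)(C)C(C)(C)C)C1 | intermediate (not isolated)
3 | (R)-4-(tert-butyldimethylsilyloxy)-3-methylcyclopent-2-en-1-one | O=C1C[C@@H](O[Si](C)(C)C(C)(C)C)C(C)=C1 | intermediate
4 | dimethyl 3-methylpentanedioate | COC(=O)CC(C)CC(=O)OC | starting material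
5 | 4-methyl-1,2-bis(trimethylsilyloxy)cyclopent-1-ene | CC1CC(O[Si](C)(C)C)=C(O[Si](C)(C)C)C1 | intermediate
6 | cis-anti-cis 10-(tert-butyldimethylsilyloxy)-1,4-dimethyl-2,6-bis(trimethylsilyloxy)tricyclo[5.3.0.0^2,6]decan-8-one | O=C1C[C@@H](O[Si](C)(C)C(C)(C)C)[C@@]2(C)[C@@H]1[C@]3(O[Si](C)(C)C)CC(C)C[C@]23O[Si](C)(C)C | intermediate
7 | cis-anti-cis 1,4-dimethyl-2,6-bis(trimethylsilyloxy)tricyclo[5.3.0.0^2,6]dec-9-en-8-one | O=C1C=C[C@@]2(C)[C@@H]1[C@]3(O[Si](C)(C)C)CC(C)C[C@]23O[Si](C)(C)C | intermediate (not isolated)
8 | cis-anti-cis 1,4-dimethyl-2,6-bis(trimethylsilyloxy)tricyclo[5.3.0.0^2,6]decan-8-one | O=C1CC[C@@]2(C)[C@@H]1[C@]3(O[Si](C)(C)C)CC(C)C[C@]23O[Si](C)(C)C | intermediate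
9 | cis-anti-cis 1,4-dimethyl-2,6-bis(trimethylsilyloxy)tricyclo[5.3.0.0^2,6]dec-8-en-8-yl trifluoromethanesulfonate | O=S(=O)(OC1=CC[C@@]2(C)[C@@H]1[C@]3(O[Si](C)(C)C)CC(C)C[C@]23O[Si](C)(C)C)C(F)(F)F | intermediate
10 | cis-anti-cis 1,4-dimethyl-8-(propan-2-yl)-2,6-bis(trimethylsilyloxy)tricyclo[5.3.0.0^2,6]dec-8-ene | CC(C)C1=CC[C@@]2(C)[C@@H]1[C@]3(O[Si](C)(C)C)CC(C)C[C@]23O[Si](C)(C)C | intermediate
11 | cis-anti-cis 1,4-dimethyl-8-(propan-2-yl)-2,6-bis(trimethylsilyloxy)tricyclo[5.3.0.0^2,6]decan-8-ol (8-OH exo) | CC(C)[C@]1(O)CC[C@@]2(C)[C@@H]1[C@]3(O[Si](C)(C)C)CC(C)C[C@]23O[Si](C)(C)C | intermediate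
12 | cis-anti-cis 1,4-dimethyl-8-(propan-2-yl)tricyclo[5.3.0.0^2,6]decane-2,6,8-triol | CC(C)[C@]1(O)CC[C@@]2(C)[C@@H]1[C@]3(O)CC(C)C[C@]23O | intermediate (not isolated)
13 | (3R,3aS,8aS)-3-hydroxy-6,8a-dimethyl-3-(propan-2-yl)perhydroazulene-4,8-dione (cis-fused) | CC(C)[C@]1(O)CC[C@@]2(C)[C@@H]1C(=O)CC(C)CC2=O | intermediate
14 | (3R,3aR,8aS)-3-hydroxy-6,8a-dimethyl-3-(propan-2-yl)perhydroazulene-4,8-dione (trans-fused) | CC(C)[C@]1(O)CC[C@@]2(C)[C@H]1C(=O)CC(C)CC2=O | intermediate
15 | (3R,3aS,4S,8aS)-3,4-dihydroxy-6,8a-dimethyl-3-(propan-2-yl)perhydroazulen-8-one | CC(C)[C@]1(O)CC[C@@]2(C)[C@H]1[C@@H](O)CC(C)CC2=O | intermediate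
16 | 3,4,5-trimethoxybenzoyl chloride | COc1cc(C(=O)Cl)cc(OC)c1OC | starting material
17 | (3R,3aS,4S,8aS)-3-hydroxy-6,8a-dimethyl-8-oxo-3-(propan-2-yl)perhydroazulen-4-yl 3,4,5-trimethoxybenzoate | CC(C)[C@]1(O)CC[C@@]2(C)[C@H]1[C@@H](OC(=O)c3cc(OC)c(OC)c(OC)c3)CC(C)CC2=O | intermediate
18 | (3R,3aS,4S,8aS)-3-hydroxy-6,8a-dimethyl-8-oxo-3-(propan-2-yl)-1,2,3,3a,4,5,8,8a-octahydroazulen-4-yl 3,4,5-trimethoxybenzoate | COc1cc(C(=O)O[C@H]2CC(C)=CC(=O)[C@@]3(C)CC[C@@](O)(C(C)C)[C@H]23)cc(OC)c1OC | target

**Step count and risks**

Total step count: 12. Longest linear sequence: 11 steps (steps 1 and 3 to 12, from 1).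

Steps most likely to fail:

Step 9. The tertiary aldol unit (C3–OH β to the C4 ketone) may open by retro-aldol cleavage of the five-membered ring, or dehydrate, faster than the ring-fusion carbon epimerises. The fallback sets out from 11 and removes the free β-hydroxyl during the base treatment. Silylation with Et3SiOTf and 2,6-lutidine should give the triethylsilyl ether of 11, F1. Selective methanolysis of the two trimethylsilyl ethers (PPTS, MeOH) and NaIO4 cleavage should give the cis-fused silyloxy dione F2. Catalytic DBU at 0 °C should then epimerise it to the trans-fused silyloxy dione F3; the silyl ether closes the retro-aldol path, and loss of silanolate from the enolate should be slower than its reprotonation under these mild conditions. HF·pyridine removes the triethylsilyl group and the route is rejoined at 14.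

Step 7. The tertiary radical is a cyclobutylcarbinyl radical and may open the cyclobutane before O2 traps it, or be trapped on both faces. The fallback sets out from 10 and replaces the radical hydration by a two-electron sequence. Epoxidation with dimethyldioxirane in acetone on the exo face should give the exo epoxide F4. LiEt3BH should open it by SN2 attack at the secondary carbon, and the route is rejoined at 11.

Step 6. β-Hydride elimination from the isopropyl–Fe intermediate may outrun C–C bond formation at this hindered alkenyl triflate, leading to reduction of the triflate or to an isomerised propyl group. The fallback sets out from 9 and brings in the three carbons as an sp2 partner. Suzuki–Miyaura coupling with isopropenylboronic acid pinacol ester (Pd(PPh3)4, K3PO4, dioxane/H2O) should give the isopropenyl diene F5. Hydrogenation with RhCl(PPh3)3 and H2 should saturate only the less hindered 1,1-disubstituted double bond, and the route is rejoined at 10.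

Further compounds
F1 | step 9 | cis-anti-cis 1,4-dimethyl-8-(propan-2-yl)-8-(triethylsilyloxy)-2,6-bis(trimethylsilyloxy)tricyclo[5.3.0.0^2,6]decane | CC(C)[C@]1(O[Si](CC)(CC)CC)CC[C@@]2(C)[C@@H]1[C@]3(O[Si](C)(C)C)CC(C)C[C@]23O[Si](C)(C)C
F2 | step 9 | (3R,3aS,8aS)-6,8a-dimethyl-3-(propan-2-yl)-3-(triethylsilyloxy)perhydroazulene-4,8-dione (cis-fused) | CC(C)[C@]1(O[Si](CC)(CC)CC)CC[C@@]2(C)[C@@H]1C(=O)CC(C)CC2=O
F3 | step 9 | (3R,3aR,8aS)-6,8a-dimethyl-3-(propan-2-yl)-3-(triethylsilyloxy)perhydroazulene-4,8-dione (trans-fused) | CC(C)[C@]1(O[Si](CC)(CC)CC)CC[C@@]2(C)[C@H]1C(=O)CC(C)CC2=O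
F4 | step 7 | exo-8,9-epoxy-1,4-dimethyl-8-(propan-2-yl)-2,6-bis(trimethylsilyloxy)tricyclo[5.3.0.0^2,6]decane | CC(C)[C@]12O[C@H]1C[C@@]3(C)[C@@H]2[C@]4(O[Si](C)(C)C)CC(C)C[C@]34O[Si](C)(C)C
F5 | step 6 | cis-anti-cis 1,4-dimethyl-8-(prop-1-en-2-yl)-2,6-bis(trimethylsilyloxy)tricyclo[5.3.0.0^2,6]dec-8-ene | CC(=C)C1=CC[C@@]2(C)[C@@H]1[C@]3(O[Si](C)(C)C)CC(C)C[C@]23O[Si](C)(C)C
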